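**Retrosynthetic overview**
1. Target 7 is cut at the C2(central)–C4(outer) biaryl bond. Both carbons are natively nucleophilic naphthol positions, so the central one is inverted to an α-keto cation (enolonium) carbon, cation 5. This cation is stored as the extended quinone 4, and its partner is the para carbon of unprotected 2.
2. Quinone 4 comes from a four-electron para–para oxidative dimerisation of 2 through daldinol 3. This sets the C4–C4' bond.
3. Naphthol 2 comes from mono-O-methylation of naphthalene-1,8-diol 1.
4. No ring is built, because all three naphthalene units come intact from 1. Bonds form in the order O–Me, C4–C4', C2–C4''.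

Assumption: the target SMILES carries no stereodescriptor. Neither biaryl axis is hindered enough to be configurationally stable: one is a 2,2'-unsubstituted 1,1'-binaphthyl axis and the other a 1,2'-type axis with a single ortho OH. There is therefore no enantiomer to select, and the compound is made as drawn.

**Step 1**
Reactants: 1 naphthalene-1,8-diol
Product: 2 8-methoxynaphthalen-1-ol
Conditions: MeI (1.05 equiv), K2CO3 (1.05 equiv), acetone, N2, 23 °C to 40 °C, 12 h
Reagents that add atoms: iodomethane, CI
Why: Williamson ether synthesis; the first OH of 1 is unusually acidic because its monoanion is held by a peri hydrogen bond, while the OH left in 2 is locked to the new OMe and is far less acidic, so alkylation stops at the mono-ether (no stereocentre is formed).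

**Step 2**
Reactants: 2 8-methoxynaphthalen-1-ol (two molecules per product)
Product: 4 (E)-5,5'-dimethoxy-[1,1'-binaphthalenylidene]-4,4'-dione, via daldinol 3 (not isolated)
Conditions: Ag2O (2.5 equiv), Na2SO4, CH2Cl2, 23 °C, dark, 2 h; filter through Celite, triturate with Et2O
Reagents that add atoms: none
Why: Silver-oxide oxidative phenol coupling of the diphenoquinone-synthesis type; the naphthoxyl radical joins at its least hindered high-spin para carbon to give 3, which is easier to oxidise than 2 and is dehydrogenated at once to 4, a compound with no OH left that is the end point of the oxidation (the less crowded E alkene is expected, and its geometry is erased in step 3).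

**Step 3**
Reactants: 4 (E)-5,5'-dimethoxy-[1,1'-binaphthalenylidene]-4,4'-dione; 2 8-methoxynaphthalen-1-ol
Product: 7 2,4-bis(4-hydroxy-5-methoxynaphthalen-1-yl)-8-methoxynaphthalen-1-ol (target), via enolonium cation 5 (not isolated), via keto tautomer 6 (not isolated)
Conditions: 2 (4 equiv), (PhO)2P(O)OH (10 mol %), CH2Cl2–(CF3)2CHOH 4:1, −20 °C to 0 °C, Ar, dark; 4 in CH2Cl2 added over 2 h; excess 2 recovered on SiO2
Reagents that add atoms: none
Why: Proposed new method: protonation of one carbonyl of 4 (made basic by chelation to its peri OMe) aromatises that half and leaves the 4-aryl-naphthoxenium cation 5, whose charge sits on C4 (quaternary, blocked) and on C2 alpha to the remaining C=O, so the para carbon of 2 attacks C2 in a formal 1,8-addition, the attacking ring rearomatises to give 6, and enolisation erases the transient C2 stereocentre to give 7, which is at the naphthol level and cannot react again as an electrophile; electron transfer followed by radical-pair collapse at the same two carbons would give the same product, slow addition of 4 into excess 2 suppresses oxidation of 7 by 4, and the closest known reaction types are the 1,8-addition of HX to diphenoquinones (giving 3-substituted 4,4'-biphenols), Brønsted-acid-catalysed arylation of quinones and quinone monoacetals by naphthols, and 1,6-addition of naphthols to para-quinone methides.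

**Compound list**
1 | naphthalene-1,8-diol | Oc1cccc2cccc(O)c12 | starting material
2 | 8-methoxynaphthalen-1-ol | COc1cccc2cccc(O)c12 | intermediate
3 | daldinol, 5,5'-dimethoxy-[1,1'-binaphthalene]-4,4'-diol (not isolated) | COc1cccc2c(-c3ccc(O)c4c(OC)cccc34)ccc(O)c12 | intermediate
4 | (E)-5,5'-dimethoxy-[1,1'-binaphthalenylidene]-4,4'-dione | COc1cccc2c1C(=O)C=C/C2=C1/C=CC(=O)c2c(OC)cccc21 | intermediate
5 | O-protonated 4, 4-(4-hydroxy-5-methoxynaphthalen-1-yl)-8-methoxy-1-oxo-1,4-dihydronaphthalen-4-ylium, charge shared by C4 and C2 (not isolated) | COc1cccc2c1C(=O)C=C[C+]2c1ccc(O)c2c(OC)cccc12 | intermediate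
6 | 2,4-bis(4-hydroxy-5-methoxynaphthalen-1-yl)-8-methoxynaphthalen-1(2H)-one, racemic at C2 (not isolated) | COc1cccc2c1C(=O)C(C=C2c1ccc(O)c2c(OC)cccc12)c1ccc(O)c2c(OC)cccc12 | intermediate
7 | 2,4-bis(4-hydroxy-5-methoxynaphthalen-1-yl)-8-methoxynaphthalen-1-ol | COc1cccc2c(-c3cc(-c4ccc(O)c5c(OC)cccc45)c4cccc(OC)c4c3O)ccc(O)c12 | target

**Total step count:** 3. **Longest linear sequence:** 3 (1 → 2 → 4 → 7; 2 enters a second time in step 3).

**Steps most likely to fail** (risk order: step 3 > step 2 > step 1). They are given in step order because the third fallback draws on a compound of the second.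

Step 1. The risks are over-methylation and a tedious separation of diol, mono-ether and di-ether. The fallback sets out from 1 and comes back at 2. Compound 1 is methylated exhaustively (Me2SO4, K2CO3, acetone, reflux) to 1,8-dimethoxynaphthalene F1. One ether is then removed by nucleophilic demethylation (NaSEt 1.2 equiv, DMF, 120 °C). The naphtholate formed in the first SN2 cleavage makes the second ArO a far poorer leaving group, so the reaction stops cleanly at 2.

Step 2. The risks are ortho–para or ortho–ortho coupling, C–O coupling, capture of 4 by unreacted 2, and light-induced closure towards a perylenequinone. The fallback sets out from 2 and comes back at 3, which is then taken on to 4.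
- Para-bromination of 2 (NBS, MeCN, −10 °C) gives 4-bromo-8-methoxynaphthalen-1-ol F2.
- Half of it is converted by Miyaura borylation (B2pin2, Pd(dppf)Cl2, KOAc, dioxane, 80 °C) into 8-methoxy-4-(4,4,5,5-tetramethyl-1,3,2-dioxaborolan-2-yl)naphthalen-1-ol F3.
- Suzuki–Miyaura coupling of F2 with F3 (Pd(OAc)2, SPhos, K3PO4, degassed dioxane–H2O, 80 °C) gives isolated, regiochemically unambiguous 3.
- A simple two-electron dehydrogenation (Ag2O 1.2 equiv, CH2Cl2, dark) gives 4.

Step 3. The main risk is redox exchange instead of C–C bond formation. In that case 4 oxidises 2 or 7, giving 3 and higher oligomers. The 3 that results can be returned to 4 with Ag2O. Other risks are attack of 2 through oxygen or its ortho carbon, and attack at the beta carbon of 4. The fallback sets out from 4 and comes back at 7. The same electrophilic alpha carbon of 4 is first captured by bromide, a small nucleophile that 4 cannot oxidise (33% HBr in AcOH, CH2Cl2, 0 °C; 1,8-addition). This gives 3-bromo-5,5'-dimethoxy-[1,1'-binaphthalene]-4,4'-diol F4 as a single mono-bromide. The biaryl bond is then closed by Suzuki–Miyaura coupling of F4 with the boronate F3 described above, which is made from 2 (Pd(OAc)2, SPhos, K3PO4, degassed dioxane–H2O, 80 °C). The product is 7.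

**Further compounds**
F1 | step 1 | 1,8-dimethoxynaphthalene | COc1cccc2cccc(OC)c12
F2 | step 2 | 4-bromo-8-methoxynaphthalen-1-ol | COc1cccc2c(Br)ccc(O)c12
F3 | step 2 | 8-methoxy-4-(4,4,5,5-tetramethyl-1,3,2-dioxaborolan-2-yl)naphthalen-1-ol | COc1cccc2c(B3OC(C)(C)C(C)(C)O3)ccc(O)c12
F4 | step 3 | 3-bromo-5,5'-dimethoxy-[1,1'-binaphthalene]-4,4'-diol | COc1cccc2c(-c3ccc(O)c4c(OC)cccc34)cc(Br)c(O)c12
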